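**Retrosynthetic overview**
1. Target ⇐ acidic removal of two MOM ethers from a thiolactone that is closed last, by 5-exo opening of a trans-epoxide by an ortho thiocarboxylate (aryl-Li + COS), with inversion at the benzylic carbon.
2. The ortho-bromoaryl trans-epoxide ⇐ Pd-catalysed, copper-mediated Stille-type coupling of aryl iodide fragment A with an enantioenriched trans-oxiranylstannane fragment B. This forms the C3–C3a bond and brings in both stereocentres, so the prenyl alkene never meets an oxidant.
3. Fragment A ⇐ hydroquinone: bis-MOM ether, double ortho-lithiation/iodination, mono-prenylation, ortho-lithiation/bromination.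
4. Fragment B ⇐ hept-1-ene: epoxidation, hydrolytic kinetic resolution, trans-selective α-lithiation/stannylation.
5. Ring order: the benzene ring is bought, the oxirane is carried in fragment B, and the thiolactone ring is formed last.

Assumption: (R,R)-(salen)Co(OAc) is taken to hydrolyse the (S)-epoxide and leave (R)-12 (use the (S,S) catalyst if the sense is opposite); a one-flask sequence without isolation is counted as one step.

**Step 1**
Reactants: 1 hydroquinone
Product: 2 1,4-bis(methoxymethoxy)benzene
Conditions: NaH, MOMCl, DMF, 0 °C → rt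
Reagents that add atoms: chloromethyl methyl ether (MOMCl), COCCl
Why: Williamson-type O-alkylation of both phenoxides installs MOM ethers that survive organolithiums and direct the later ortho-metalations.

**Step 2**
Reactants: 2 1,4-bis(methoxymethoxy)benzene
Product: 4 1,4-diiodo-2,5-bis(methoxymethoxy)benzene, via 2,5-dilithio arene 3 (not isolated)
Conditions: n-BuLi (3 equiv), TMEDA, Et2O, 0 °C → rt; then I2, THF, −78 °C → rt
Reagents that add atoms: iodine, II
Why: Double directed ortho-metalation, in which each OMOM group directs one lithiation and the second lithium goes para to the first, followed by iodinolysis to give the 2,5-diiodide.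

**Step 3**
Reactants: 4 1,4-diiodo-2,5-bis(methoxymethoxy)benzene; 5 prenyl bromide
Product: 7 1-iodo-2,5-bis(methoxymethoxy)-4-(3-methylbut-2-en-1-yl)benzene, via arylmagnesium chloride 6 (not isolated)
Conditions: i-PrMgCl·LiCl (1.05 equiv), THF, −40 °C; then Li2CuCl4 (5 mol %), 5, −40 → 0 °C
Reagents that add atoms: none
Why: Knochel iodine–magnesium exchange stops cleanly at the mono-Grignard because the first exchange deactivates the second iodide, and copper-catalysed SN2 allylation gives the linear prenyl arene.

**Step 4**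
Reactants: 7 1-iodo-2,5-bis(methoxymethoxy)-4-(3-methylbut-2-en-1-yl)benzene
Product: 9 3-bromo-2-iodo-1,4-bis(methoxymethoxy)-5-(3-methylbut-2-en-1-yl)benzene, via aryllithium 8 (not isolated)
Conditions: lithium 2,2,6,6-tetramethylpiperidide (LiTMP), THF, −78 °C; then BrCCl2CCl2Br, −78 °C → rt
Reagents that add atoms: 1,2-dibromo-1,1,2,2-tetrachloroethane, BrC(Cl)(Cl)C(Cl)(Cl)Br
Why: Directed ortho-lithiation removes the most acidic ring proton, the one flanked by iodine and OMOM, and electrophilic bromination then gives an iodide for the coupling and a bromide for the later lithiation.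

**Step 5**
Reactants: 10 hept-1-ene
Product: 11 rac-2-pentyloxirane
Conditions: mCPBA, CH2Cl2, 0 °C → rt
Reagents that add atoms: 3-chloroperbenzoic acid (mCPBA), OOC(=O)c1cccc(Cl)c1
Why: Prilezhaev epoxidation of a terminal alkene.

**Step 6**
Reactants: 11 rac-2-pentyloxirane
Product: 12 (R)-2-pentyloxirane
Conditions: (R,R)-(salen)Co(OAc) (0.5 mol %; trivalent cobalt, salen = N,N′-bis(3,5-di-tert-butylsalicylidene)cyclohexane-1,2-diamine dianion), H2O (0.55 equiv), neat, 0 °C → rt; distillation
Reagents that add atoms: none
Why: Jacobsen hydrolytic kinetic resolution hydrolyses the S epoxide and leaves the R epoxide in high ee, which fixes the future C1′ carbinol configuration.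

**Step 7**
Reactants: 12 (R)-2-pentyloxirane
Product: 14 (2R,3R)-tributyl(3-pentyloxiran-2-yl)stannane, via oxiranyllithium 13 (not isolated)
Conditions: Bu3SnCl, lithium 2,2,6,6-tetramethylpiperidide (LiTMP), THF, −78 → 0 °C (in situ trapping)
Reagents that add atoms: tributyltin chloride, CCCC[Sn](Cl)(CCCC)CCCC
Why: LiTMP-mediated α-lithiation of a terminal epoxide takes the proton trans to the pentyl group, and in situ stannylation with retention stores the trans-oxiranyl anion as a stable, configurationally defined stannane.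

**Step 8**
Reactants: 14 (2R,3R)-tributyl(3-pentyloxiran-2-yl)stannane; 9 3-bromo-2-iodo-1,4-bis(methoxymethoxy)-5-(3-methylbut-2-en-1-yl)benzene
Product: 16 (2R,3R)-2-[2-bromo-3,6-bis(methoxymethoxy)-4-(3-methylbut-2-en-1-yl)phenyl]-3-pentyloxirane, via oxiranylcopper 15 (not isolated)
Conditions: CuCl (1.5 equiv), CsF (2 equiv), Pd2(dba)3 (2.5 mol %), AsPh3 (20 mol %), DMF, 40 °C
Reagents that add atoms: none
Why: Proposed new method: stereoretentive Stille-type arylation of a non-stabilised, enantioenriched trans-oxiranyl tributylstannane with a di-ortho-substituted aryl iodide under Pd catalysis with CuCl and CsF, expected to work because fluoride-driven tin-to-copper exchange is retentive and transfers the oxiranyl group (a carbon of high s-character, assisted by the ring oxygen) in preference to butyl, the oxiranylcopper 15 (monovalent copper) passes the group with retention to the arylpalladium iodide (divalent palladium) that forms by oxidative addition into C–I and not the flanking C–Br, reductive elimination is fast for this sp2-like carbon, β-hydride elimination would need an oxirene and β-oxygen elimination is geometrically disfavoured in the three-membered ring; the closest known reaction types are the stereoretentive Pd/Cu Stille couplings of α-alkoxyalkyl- and α-acyloxyalkylstannanes, the Stille coupling of cyclopropylstannanes and the retentive Suzuki coupling of α-alkoxyalkyl trifluoroborates.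

**Step 9**
Reactants: 16 (2R,3R)-2-[2-bromo-3,6-bis(methoxymethoxy)-4-(3-methylbut-2-en-1-yl)phenyl]-3-pentyloxirane; 17 carbonyl sulfide
Product: 21 asperglaucin A, via aryllithium 18 (not isolated), via lithium thiocarboxylate 19 (not isolated), via bis-MOM thiolactone 20 (not isolated)
Conditions: t-BuLi (2.1 equiv), THF, −78 °C; COS, −78 → 40 °C; then HCl (2 M in MeOH), 25 °C
Reagents that add atoms: none
Why: Bromine–lithium exchange and thiocarboxylation with COS place a sulfur nucleophile ortho to the epoxide, whose 5-exo-tet SN2 opening at the benzylic carbon inverts it to 3S while C1′ stays R, and the methanolic HCl quench then cleaves both MOM acetals.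

**Compound list**
1 | hydroquinone (benzene-1,4-diol) | Oc1ccc(O)cc1 | starting material
2 | 1,4-bis(methoxymethoxy)benzene | COCOc1ccc(OCOC)cc1 | intermediate
3 | 2,5-dilithio-1,4-bis(methoxymethoxy)benzene | [Li]c1cc(OCOC)c([Li])cc1OCOC | intermediate
4 | 1,4-diiodo-2,5-bis(methoxymethoxy)benzene | COCOc1cc(I)c(OCOC)cc1I | intermediate
5 | prenyl bromide (1-bromo-3-methylbut-2-ene) | CC(C)=CCBr | starting material
6 | [4-iodo-2,5-bis(methoxymethoxy)phenyl]magnesium chloride | COCOc1cc([Mg]Cl)c(OCOC)cc1I | intermediate
7 | 1-iodo-2,5-bis(methoxymethoxy)-4-(3-methylbut-2-en-1-yl)benzene | COCOc1cc(CC=C(C)C)c(OCOC)cc1I | intermediate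
8 | [2-iodo-3,6-bis(methoxymethoxy)-5-(3-methylbut-2-en-1-yl)phenyl]lithium | COCOc1cc(CC=C(C)C)c(OCOC)c([Li])c1I | intermediate
9 | 3-bromo-2-iodo-1,4-bis(methoxymethoxy)-5-(3-methylbut-2-en-1-yl)benzene | COCOc1cc(CC=C(C)C)c(OCOC)c(Br)c1I | intermediate
10 | hept-1-ene | C=CCCCCC | starting material
11 | rac-2-pentyloxirane | CCCCCC1CO1 | intermediate
12 | (R)-2-pentyloxirane | CCCCC[C@@H]1CO1 | intermediate
13 | (2R,3R)-(3-pentyloxiran-2-yl)lithium (trans) | CCCCC[C@H]1O[C@@H]1[Li] | intermediate
14 | (2R,3R)-tributyl(3-pentyloxiran-2-yl)stannane | CCCCC[C@H]1O[C@@H]1[Sn](CCCC)(CCCC)CCCC | intermediate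
15 | (2R,3R)-(3-pentyloxiran-2-yl)copper (trans) | CCCCC[C@H]1O[C@@H]1[Cu] | intermediate
16 | (2R,3R)-2-[2-bromo-3,6-bis(methoxymethoxy)-4-(3-methylbut-2-en-1-yl)phenyl]-3-pentyloxirane | CCCCC[C@H]1O[C@@H]1c1c(Br)c(OCOC)c(CC=C(C)C)cc1OCOC | intermediate
17 | carbonyl sulfide | O=C=S | starting material
18 | [3,6-bis(methoxymethoxy)-5-(3-methylbut-2-en-1-yl)-2-[(2R,3R)-3-pentyloxiran-2-yl]phenyl]lithium | CCCCC[C@H]1O[C@@H]1c1c([Li])c(OCOC)c(CC=C(C)C)cc1OCOC | intermediate
19 | lithium 3,6-bis(methoxymethoxy)-5-(3-methylbut-2-en-1-yl)-2-[(2R,3R)-3-pentyloxiran-2-yl]benzenecarbothioate | [Li+].CCCCC[C@H]1O[C@@H]1c1c(C(=O)[S-])c(OCOC)c(CC=C(C)C)cc1OCOC | intermediate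
20 | (3S)-3-[(1R)-1-hydroxyhexyl]-4,7-bis(methoxymethoxy)-6-(3-methylbut-2-en-1-yl)-2-benzothiophen-1(3H)-one (formed as its lithium alkoxide) | CCCCC[C@@H](O)[C@H]1SC(=O)c2c(OCOC)c(CC=C(C)C)cc(OCOC)c21 | intermediate
21 | asperglaucin A, (3S)-4,7-dihydroxy-3-[(1R)-1-hydroxyhexyl]-6-(3-methylbut-2-en-1-yl)-2-benzothiophen-1(3H)-one | CCCCC[C@@H](O)[C@H]1SC(=O)c2c(O)c(CC=C(C)C)cc(O)c21 | target

**Step count**
Total: 9 steps. Longest linear sequence: 6 steps (1, 2, 3, 4, 8, 9). Fragment B (steps 5 to 7) is made in parallel.

**Three steps most likely to fail, with fallbacks**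

Step 8, the proposed new oxiranylstannane coupling. The oxiranyl group may leave tin too slowly (butyl transfer or protodestannylation instead), the oxiranylcopper may decompose, or the hindered arylpalladium species may not accept it. The fallback uses known chemistry, sets out from 9 and comes back at 16. Heptanal is α-chlorinated with N-chlorosuccinimide and a chiral 2,5-diphenylpyrrolidine catalyst (the enantiomer giving the S aldehyde) to (S)-2-chloroheptanal F1. Compound 9 undergoes selective iodine–magnesium exchange with i-PrMgCl·LiCl at −40 °C to [2-bromo-3,6-bis(methoxymethoxy)-4-(3-methylbut-2-en-1-yl)phenyl]magnesium chloride F2. Addition of F2 to F1 at −78 °C under Cornforth–Felkin control gives the anti chlorohydrin (1R,2S)-1-[2-bromo-3,6-bis(methoxymethoxy)-4-(3-methylbut-2-en-1-yl)phenyl]-2-chloroheptan-1-ol F3. KOH in EtOH closes F3, with inversion at the C–Cl carbon, to the trans-epoxide 16.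

Step 9, the lithiation/COS/epoxide-opening cascade with acidic finish. The risks are sluggish opening of the hindered benzylic epoxide by the lithium thiocarboxylate, attack of the aryllithium on the epoxide, acyl transfer from sulfur to the new alkoxide before the quench, and acid-induced chroman formation from the prenyl phenol. The fallback changes to a palladium carbonylation, sets out from 16 and comes back at 21. Thioacetic acid opens 16 at the benzylic carbon with inversion to S-{(1S,2R)-1-[2-bromo-3,6-bis(methoxymethoxy)-4-(3-methylbut-2-en-1-yl)phenyl]-2-hydroxyheptyl} ethanethioate F4. K2CO3 in MeOH at 0 °C removes the S-acetyl group to give (1S,2R)-1-[2-bromo-3,6-bis(methoxymethoxy)-4-(3-methylbut-2-en-1-yl)phenyl]-1-sulfanylheptan-2-ol F5. Pd(OAc)2, Xantphos, CO (1 atm) and K2CO3 in toluene at 80 °C then close F5 by intramolecular thiocarbonylation to 20. Compound 20 is isolated and treated with HCl in MeOH to give 21.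

Step 2, the double ortho-lithiation/iodination. The risk is incomplete second lithiation, giving mono-iodide or regioisomers. The fallback replaces directed metalation by electrophilic bromination and halogen exchange, sets out from 1 and comes back at 4. Hydroquinone is brominated with Br2 in AcOH to 2,5-dibromobenzene-1,4-diol F6. NaH and MOMCl give 1,4-dibromo-2,5-bis(methoxymethoxy)benzene F7. Copper-catalysed aromatic halogen exchange (CuI 10 mol %, N,N′-dimethylethane-1,2-diamine, NaI, dioxane, 110 °C) converts F7 into 4.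

**Further compounds**
F1 | step 8 | (S)-2-chloroheptanal | CCCCC[C@H](Cl)C=O
F2 | step 8 | [2-bromo-3,6-bis(methoxymethoxy)-4-(3-methylbut-2-en-1-yl)phenyl]magnesium chloride | COCOc1cc(CC=C(C)C)c(OCOC)c(Br)c1[Mg]Cl
F3 | step 8 | (1R,2S)-1-[2-bromo-3,6-bis(methoxymethoxy)-4-(3-methylbut-2-en-1-yl)phenyl]-2-chloroheptan-1-ol | CCCCC[C@H](Cl)[C@H](O)c1c(Br)c(OCOC)c(CC=C(C)C)cc1OCOC
F4 | step 9 | S-{(1S,2R)-1-[2-bromo-3,6-bis(methoxymethoxy)-4-(3-methylbut-2-en-1-yl)phenyl]-2-hydroxyheptyl} ethanethioate | CCCCC[C@@H](O)[C@H](c1c(Br)c(OCOC)c(CC=C(C)C)cc1OCOC)SC(C)=O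
F5 | step 9 | (1S,2R)-1-[2-bromo-3,6-bis(methoxymethoxy)-4-(3-methylbut-2-en-1-yl)phenyl]-1-sulfanylheptan-2-ol | CCCCC[C@@H](O)[C@@H](S)c1c(Br)c(OCOC)c(CC=C(C)C)cc1OCOC
F6 | step 2 | 2,5-dibromobenzene-1,4-diol | Oc1cc(Br)c(O)cc1Br
F7 | step 2 | 1,4-dibromo-2,5-bis(methoxymethoxy)benzene | COCOc1cc(Br)c(OCOC)cc1Br
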